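The rate constants are assumed; the result is computed.

Capture is the slow exit from this cycle: catalyst intermediate D is captured at 0.10 s⁻¹ with c(capture agent) as charged, and moves on to catalyst intermediate E at 3.1 s⁻¹. Yet capture has no way back.

substrate 0.10 M; partner 0.0900 M; capture agent 0.0100 M; free catalyst 1.4 mM

    substrate + free catalyst → catalyst intermediate A (k1 = 30 L mol⁻¹ s⁻¹)
    catalyst intermediate A → catalyst intermediate B (k2 = 4.4 s⁻¹)
    partner + catalyst intermediate B ⇌ catalyst intermediate C (K3 = 20 L mol⁻¹, k3 = 44 L mol⁻¹ s⁻¹)
    catalyst intermediate C → by-product + catalyst intermediate D (k4 = 4.2 s⁻¹)
    catalyst intermediate D ⇌ catalyst intermediate E (K5 = 31, k5 = 3.1 s⁻¹)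
    catalyst intermediate E → free catalyst + product (k6 = 5.2 s⁻¹)
    capture agent + catalyst intermediate D → trapped intermediate (k7 = 10 L mol⁻¹ s⁻¹)

- the form that holds most of the catalyst when 30% of the substrate are converted (catalyst intermediate A / catalyst intermediate D / catalyst intermediate C / trapped intermediate / free catalyst / catalyst intermediate B)
- its share of the catalyst then
- factor on the rate of making product when 30% of the substrate are converted if partner is charged twice over
- factor on the rate when 30% of the substrate are converted if free catalyst is charged at 8.0 mM instead

The reckoning by hand runs in short steps.

1. Capture takes 3.12% of the catalyst passing through D. This capture share per pass is the capture rate over capture plus onward rate, a branching fraction.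

2. Each converted substrate counts as one pass through D. The count belongs to the flask, not to each catalyst, so 30.0 mM converted gives 0.938 mM of trapped intermediate. That is less than the 1.4 mM charged, a share of 67.0%.

3. The weak link is c(capture agent), taken so far as charged. Capture consumes part of it, so its mean over the run is nearer 9.53 mM. The capture share per pass falls to 2.98%, which gives 0.895 mM trapped.

4. The number to commit to is a share of 63.9%. Trapped intermediate is then the largest form.

5. By this reckoning the working catalyst in this flask is 0.505 mM. With 8.0 mM charged, the same conversion traps about the same amount, a share of 11.2%, and leaves 7.11 mM working. Taking the rate per working catalyst as equal at equal conversion, the load factor is 14.1. This reckoning gives no partner factor.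

The forecast names trapped intermediate at 65%, with a partner factor of 1.2 and a load factor of 14.7. Its ground: “Each turnover loses about 3% of the catalyst to irreversible capture at D”. Its load factor stands above the one reckoned here.

The simulation gives trapped intermediate at 64.4%, a partner factor of 1.20 and a load factor of 14.8.

In the flask as charged, catalyst intermediate E falls back at 0.019 of the rate at which it goes on, at 18.5 s. Trapped intermediate per substrate converted in that flask reads 3.01% at 30% conversion, beside the 2.98% reckoned. With free catalyst charged at 8.0 mM instead, at the same conversion, trapped intermediate holds 9.63% of the catalyst, against the 11.2% reckoned. With that other charge of free catalyst, the same reading is 2.57% per substrate converted.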